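The target is cut at C12–C13, the bond between the second CH2 of the chain on C9 (ring B) and the methine that carries C16. The key step exploits the 1,3-relationship of C13 to the C15 ester carbonyl: C13 is the β-carbon of a crotonate. A copper-catalysed asymmetric conjugate addition of the Grignard reagent of the complete A/B-ring bromide to the crotonate of 1,3-disilylated glycerol forms C12–C13, sets C13 (R) under catalyst control and delivers the whole acylglycerol in one operation. The bicyclic bromide comes from (R)-pulegone, whose stereocentre becomes C8 and whose isopropylidene becomes C4 with its two methyls; ring A is closed by McMurry coupling.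

Key step: step 10

Numbering: halimane numbering is used throughout (ring A: C1–C5 and C10; ring B: C5–C10; C17 on C8, C20 on C9, C18/C19 on C4, side chain C11–C16, ester carbonyl C15).

Assumption: of the two enantiomers of the Josiphos ligand 1-[2-(diphenylphosphino)ferrocenyl]ethyldicyclohexylphosphine, (R,Sp) or (S,Rp), the one that delivers a primary alkyl group to the Si face of C-β of an (E)-crotonate is used; it is identified in a trial run with 3,3-dimethylbutylmagnesium bromide and ester 18.

Step 1
Reactants: 1 (R)-(+)-pulegone; 2 but-3-en-1-ylmagnesium bromide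
Product: 4 (2S,5R)-5-methyl-2-(2-methylhex-5-en-2-yl)cyclohexan-1-one, via magnesium enolate 3 (not isolated)
Conditions: CuBr·SMe2 (10 mol%), Et2O/THF, −20 °C; 1 M HCl; then KOH, EtOH/H2O, reflux
Reagents that add atoms: but-3-en-1-ylmagnesium bromide, C=CCC[Mg]Br
Why: Copper-catalysed 1,4-addition of the Grignard reagent to the s-cis enone builds the quaternary C4 (the two pulegone methyls become C18/C19), and base equilibration of the epimerisable C5 should favour the trans, diequatorial (5S) isomer as in related pulegone adducts, C8 coming unchanged from 1 (any cis epimer carried on is corrected in step 2).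

Step 2
Reactants: 4
Product: 6 (2S,3R,6S)-2,3-dimethyl-6-(2-methylhex-5-en-2-yl)cyclohexan-1-one, via lithium enolate 5 (not isolated)
Conditions: LiN(i-Pr)2, THF, −78 °C; MeI, −78 → 0 °C; then NaOMe (cat.), MeOH, rt
Reagents that add atoms: iodomethane, CI
Why: Kinetic enolate alkylation, in which the amide base removes a proton from the unhindered C9 methylene and not from the C5 methine next to the quaternary C4, followed by methoxide equilibration that should settle both α-centres in the all-equatorial arrangement (C9 is enolised again in step 3, so its configuration here is not critical).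

Step 3
Reactants: 6; 7 tert-butyl bromoacetate
Product: 9 tert-butyl 2-[(1R,3S,6R)-1,6-dimethyl-3-(2-methylhex-5-en-2-yl)-2-oxocyclohexyl]acetate, via lithium enolate 8 (not isolated)
Conditions: LiN(i-Pr)2, THF, −78 → 0 °C; DMPU, 7, −78 °C → rt
Reagents that add atoms: tert-butyl bromoacetate, CC(C)(C)OC(=O)CBr
Why: Enolate alkylation in which the base removes the axial C9–H (the C5–H is shielded by the quaternary C4) and the reactive α-bromo ester attacks the tetrasubstituted enolate along the axial trajectory (chair-like transition state, α-face) of the half-chair whose C5 tert-alkyl group and C8 methyl stay pseudo-equatorial, which should place CH2CO2t-Bu axial and cis to the C8 methyl and leave the C9 methyl equatorial (9R).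

Step 4
Reactants: 9
Product: 11 tert-butyl 2-[(1R,3S,6R)-1,6-dimethyl-3-(2-methyl-5-oxopentan-2-yl)-2-oxocyclohexyl]acetate, via ozonide 10 (not isolated)
Conditions: O3, CH2Cl2, −78 °C; PPh3, −78 °C → rt
Reagents that add atoms: ozone, [O-][O+]=O
Why: Ozonolysis with reductive work-up cleaves the only C=C bond of 9 to the C1 aldehyde under neutral conditions that leave the ketone, the tert-butyl ester and the epimerisable C5 untouched.

Step 5
Reactants: 11
Product: 12 tert-butyl 2-[(1R,2R,4aS)-1,2,5,5-tetramethyl-1,2,3,4,4a,5,6,7-octahydronaphthalen-1-yl]acetate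
Conditions: TiCl3(DME)1.5, Zn–Cu couple, DME, reflux, slow addition of 11 (high dilution)
Reagents that add atoms: none
Why: Intramolecular McMurry coupling, in which low-valent titanium joins the aldehyde carbon C1 to the ketone carbon C10 and deoxygenates, closes ring A as a six-membered ring and places the double bond at C1=C10 with no regiochemical choice, the tert-butyl ester reacting more slowly than the carbonyl pair.

Step 6
Reactants: 12
Product: 13 2-[(1R,2R,4aS)-1,2,5,5-tetramethyl-1,2,3,4,4a,5,6,7-octahydronaphthalen-1-yl]ethan-1-ol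
Conditions: LiAlH4, THF, 0 °C → reflux
Reagents that add atoms: none
Why: Hydride reduction of the ester gives the primary alcohol at C12, and the isolated trisubstituted alkene is inert to LiAlH4.

Step 7
Reactants: 13
Product: 14 (1R,2R,4aS)-1-(2-bromoethyl)-1,2,5,5-tetramethyl-1,2,3,4,4a,5,6,7-octahydronaphthalene
Conditions: CBr4, PPh3, CH2Cl2, 0 °C
Reagents that add atoms: tetrabromomethane, BrC(Br)(Br)Br
Why: The Appel reaction converts the primary alcohol to the bromide under neutral conditions that do not touch the acid-sensitive C1=C10 alkene.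

Step 8
Reactants: 15 glycerol
Product: 16 1,3-bis[(tert-butyldimethylsilyl)oxy]propan-2-ol
Conditions: TBSCl (2 equiv), imidazole, DMF, 0 °C
Reagents that add atoms: tert-butyldimethylsilyl chloride, CC(C)(C)[Si](C)(C)Cl
Why: The two primary hydroxyls of glycerol are silylated much faster than the secondary one, so two equivalents of the bulky chlorosilane should give the 1,3-bis-silyl ether.

Step 9
Reactants: 16; 17 (E)-but-2-enoic acid (crotonic acid)
Product: 18 1,3-bis[(tert-butyldimethylsilyl)oxy]propan-2-yl (2E)-but-2-enoate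
Conditions: DCC, DMAP (cat.), CH2Cl2, 0 °C → rt
Reagents that add atoms: (E)-but-2-enoic acid, C/C=C/C(=O)O
Why: Steglich esterification acylates the free secondary hydroxyl, and a carbodiimide is used instead of the acid chloride with an amine base to avoid ketene-mediated deconjugation, so the E-crotonate geometry is kept.

Step 10
Reactants: 14; 18
Product: 21 1,3-bis[(tert-butyldimethylsilyl)oxy]propan-2-yl (3R)-3-methyl-5-[(1R,2R,4aS)-1,2,5,5-tetramethyl-1,2,3,4,4a,5,6,7-octahydronaphthalen-1-yl]pentanoate, via Grignard reagent 19 (not isolated), via magnesium enolate 20 (not isolated)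
Conditions: Mg turnings, Et2O, reflux; then CuBr·SMe2 (5 mol%), Josiphos ligand (6 mol%, enantiomer as assumed above), t-BuOMe, −75 °C, slow addition of 18 (1.3 equiv); MeOH, aq NH4Cl
Reagents that add atoms: 1,3-bis[(tert-butyldimethylsilyl)oxy]propan-2-yl (2E)-but-2-enoate (18), C/C=C/C(=O)OC(CO[Si](C)(C)C(C)(C)C)CO[Si](C)(C)C(C)(C)C
Why: Transmetallation of 19 to the monovalent copper–diphosphine complex, π-complexation to the enoate, oxidative addition at C-β to a σ-alkyl trivalent copper species and reductive elimination form the C12–C13 bond and give magnesium enolate 20, which is protonated on work-up. The closest known reaction type is the CuBr·SMe2/Josiphos-catalysed enantioselective conjugate addition of primary alkylmagnesium bromides to (E)-α,β-unsaturated esters, for which simple crotonates are typical substrates; here only the ester alcohol is larger. No ring is closed. The new stereocentre C13 is set by the catalyst, which delivers the alkyl group to the Si face of C-β to give 13R; the nearest stereocentre of the nucleophile (C9) is three bonds from C13 and should not perturb this, so a single diastereomer is expected. The step needs 1,4- over 1,2-selectivity and one enoate face: the first is secured by copper catalysis at −75 °C, slow addition of the ester and its hindered secondary alkoxy group, the second by the ligand together with the geometrically pure E-crotonate (a Z-enoate would give the opposite sense).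

Step 11
Reactants: 21
Product: 22 1,3-dihydroxypropan-2-yl (3R)-3-methyl-5-[(1R,2R,4aS)-1,2,5,5-tetramethyl-1,2,3,4,4a,5,6,7-octahydronaphthalen-1-yl]pentanoate (target)
Conditions: HF·pyridine, pyridine, THF, 0 °C; purification on boric acid-treated silica
Reagents that add atoms: none
Why: Fluoride cleavage of the two primary silyl ethers under buffered, weakly acidic conditions at 0 °C is chosen because base or untreated silica promotes 2→1 acyl migration in 2-acylglycerols, and the ester, C13 and the C1=C10 alkene are untouched.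

Compound list
1 | (R)-(+)-pulegone, (5R)-5-methyl-2-(propan-2-ylidene)cyclohexan-1-one | C[C@@H]1CCC(=C(C)C)C(=O)C1 | starting material
2 | but-3-en-1-ylmagnesium bromide | C=CCC[Mg]Br | starting material
3 | bromomagnesium enolate of the 1,4-adduct of 1 and 2 | C[C@@H]1CCC(C(C)(C)CCC=C)=C(O[Mg]Br)C1 | intermediate
4 | (2S,5R)-5-methyl-2-(2-methylhex-5-en-2-yl)cyclohexan-1-one | C[C@@H]1CC[C@@H](C(C)(C)CCC=C)C(=O)C1 | intermediate
5 | lithium enolate of 4 (towards C9) | C[C@@H]1CC[C@@H](C(C)(C)CCC=C)C(O[Li])=C1 | intermediate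
6 | (2S,3R,6S)-2,3-dimethyl-6-(2-methylhex-5-en-2-yl)cyclohexan-1-one | C[C@@H]1CC[C@@H](C(C)(C)CCC=C)C(=O)[C@H]1C | intermediate
7 | tert-butyl bromoacetate | CC(C)(C)OC(=O)CBr | starting material
8 | lithium enolate of 6 (towards C9) | C[C@@H]1CC[C@@H](C(C)(C)CCC=C)C(O[Li])=C1C | intermediate
9 | tert-butyl 2-[(1R,3S,6R)-1,6-dimethyl-3-(2-methylhex-5-en-2-yl)-2-oxocyclohexyl]acetate | C[C@@H]1CC[C@@H](C(C)(C)CCC=C)C(=O)[C@]1(C)CC(=O)OC(C)(C)C | intermediate
10 | ozonide (1,2,4-trioxolane) of the vinyl group of 9, mixture at the ozonide carbon | C[C@@H]1CC[C@@H](C(C)(C)CCC2OCOO2)C(=O)[C@]1(C)CC(=O)OC(C)(C)C | intermediate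
11 | tert-butyl 2-[(1R,3S,6R)-1,6-dimethyl-3-(2-methyl-5-oxopentan-2-yl)-2-oxocyclohexyl]acetate | C[C@@H]1CC[C@@H](C(C)(C)CCC=O)C(=O)[C@]1(C)CC(=O)OC(C)(C)C | intermediate
12 | tert-butyl 2-[(1R,2R,4aS)-1,2,5,5-tetramethyl-1,2,3,4,4a,5,6,7-octahydronaphthalen-1-yl]acetate | CC(C)(C)OC(=O)C[C@@]1(C)C2=CCCC(C)(C)[C@@H]2CC[C@H]1C | intermediate
13 | 2-[(1R,2R,4aS)-1,2,5,5-tetramethyl-1,2,3,4,4a,5,6,7-octahydronaphthalen-1-yl]ethan-1-ol | OCC[C@@]1(C)C2=CCCC(C)(C)[C@@H]2CC[C@H]1C | intermediate
14 | (1R,2R,4aS)-1-(2-bromoethyl)-1,2,5,5-tetramethyl-1,2,3,4,4a,5,6,7-octahydronaphthalene | BrCC[C@@]1(C)C2=CCCC(C)(C)[C@@H]2CC[C@H]1C | intermediate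
15 | glycerol | OCC(O)CO | starting material
16 | 1,3-bis[(tert-butyldimethylsilyl)oxy]propan-2-ol | CC(C)(C)[Si](C)(C)OCC(O)CO[Si](C)(C)C(C)(C)C | intermediate
17 | (E)-but-2-enoic acid (crotonic acid) | C/C=C/C(=O)O | starting material
18 | 1,3-bis[(tert-butyldimethylsilyl)oxy]propan-2-yl (2E)-but-2-enoate | C/C=C/C(=O)OC(CO[Si](C)(C)C(C)(C)C)CO[Si](C)(C)C(C)(C)C | intermediate
19 | {2-[(1R,2R,4aS)-1,2,5,5-tetramethyl-1,2,3,4,4a,5,6,7-octahydronaphthalen-1-yl]ethyl}magnesium bromide | Br[Mg]CC[C@@]1(C)C2=CCCC(C)(C)[C@@H]2CC[C@H]1C | intermediate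
20 | bromomagnesium ester enolate of 21 (C14=C15, geometry not defined) | C[C@H](CC[C@@]1(C)C2=CCCC(C)(C)[C@@H]2CC[C@H]1C)C=C(O[Mg]Br)OC(CO[Si](C)(C)C(C)(C)C)CO[Si](C)(C)C(C)(C)C | intermediate
21 | 1,3-bis[(tert-butyldimethylsilyl)oxy]propan-2-yl (3R)-3-methyl-5-[(1R,2R,4aS)-1,2,5,5-tetramethyl-1,2,3,4,4a,5,6,7-octahydronaphthalen-1-yl]pentanoate | C[C@H](CC[C@@]1(C)C2=CCCC(C)(C)[C@@H]2CC[C@H]1C)CC(=O)OC(CO[Si](C)(C)C(C)(C)C)CO[Si](C)(C)C(C)(C)C | intermediate
22 | 1,3-dihydroxypropan-2-yl (3R)-3-methyl-5-[(1R,2R,4aS)-1,2,5,5-tetramethyl-1,2,3,4,4a,5,6,7-octahydronaphthalen-1-yl]pentanoate | C[C@H](CC[C@@]1(C)C2=CCCC(C)(C)[C@@H]2CC[C@H]1C)CC(=O)OC(CO)CO | target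

Total step count: 11. Longest linear sequence: 9 steps (steps 1–7, 10, 11); steps 8–9 make the acceptor 18.

Steps most likely to fail

Step 3. Attack of the bromoacetate on the equatorial (β) face of enolate 8 may compete with axial attack, so the facial selectivity at the quaternary C9 may be poor, and this centre cannot be corrected later. The fallback sets out from 1 and makes C9 quaternary on pulegone itself, where the only control element is the neighbouring C8 methyl. Kinetic α′-deprotonation (LiN(i-Pr)2, THF/DMPU, −78 °C) and alkylation with tert-butyl(2-iodoethoxy)dimethylsilane should give (2S,3R)-2-{2-[(tert-butyldimethylsilyl)oxy]ethyl}-3-methyl-6-(propan-2-ylidene)cyclohexan-1-one F1. A second α′-deprotonation and MeI, which should enter anti to the C8 methyl held pseudoaxial by A(1,2) strain, should give the (2R,3R)-2,3-dimethyl analogue F2 with the chain cis to the C8 methyl. CuBr·SMe2-catalysed addition of 2, base equilibration and chromatographic separation of the C5 epimers (no strong thermodynamic bias is expected once C9 is quaternary) should give (2R,3R,6S)-2-{2-[(tert-butyldimethylsilyl)oxy]ethyl}-2,3-dimethyl-6-(2-methylhex-5-en-2-yl)cyclohexan-1-one F3. Ozonolysis (O3; PPh3) then gives keto aldehyde 4-[(1S,3R,4R)-3-{2-[(tert-butyldimethylsilyl)oxy]ethyl}-3,4-dimethyl-2-oxocyclohexyl]-4-methylpentanal F4, McMurry coupling as in step 5 gives the silyl ether tert-butyldimethyl{2-[(1R,2R,4aS)-1,2,5,5-tetramethyl-1,2,3,4,4a,5,6,7-octahydronaphthalen-1-yl]ethoxy}silane F5, and TBAF in THF returns to the route at 13.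

Step 5. Reductive coupling at the ketone C10, which is flanked by the quaternary C9 and the neopentyl-type C5, may be slow, so that simple reduction of the aldehyde, intermolecular pinacol coupling or attack on the ester takes over. The fallback sets out from 9 (before ozonolysis): Takai–Lombardo methylenation (Zn, CH2Br2, TiCl4, THF/CH2Cl2) of the ketone should give the diene tert-butyl 2-[(1R,3S,6R)-1,6-dimethyl-2-methylidene-3-(2-methylhex-5-en-2-yl)cyclohexyl]acetate F6, and ring-closing metathesis with the second-generation Grubbs catalyst RuCl2(H2IMes)(PCy3)(=CHPh) in toluene at 80 °C should close ring A and return to the route at 12.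

Step 10. Because the ester alcohol is a bulky secondary bis-silyloxypropanol instead of the usual methyl group, the catalyst may lose facial selectivity at C13 or the rate of the catalysed 1,4-addition may fall until uncatalysed 1,2-addition competes. The fallback sets out from 14 (as Grignard reagent 19) and uses the best-precedented acceptor class, a thioester, with the glycerol unit attached afterwards. Addition of 19 to S-ethyl (2E)-but-2-enethioate F7 under the same CuBr·SMe2/Josiphos conditions should give S-ethyl (3R)-3-methyl-5-[(1R,2R,4aS)-1,2,5,5-tetramethyl-1,2,3,4,4a,5,6,7-octahydronaphthalen-1-yl]pentanethioate F8. Hydrolysis with LiOH in THF/H2O gives (3R)-3-methyl-5-[(1R,2R,4aS)-1,2,5,5-tetramethyl-1,2,3,4,4a,5,6,7-octahydronaphthalen-1-yl]pentanoic acid F9, and Steglich esterification of F9 with 16 (DCC, DMAP, CH2Cl2) returns to the route at 21.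

Further compounds
F1 | step 3 | (2S,3R)-2-{2-[(tert-butyldimethylsilyl)oxy]ethyl}-3-methyl-6-(propan-2-ylidene)cyclohexan-1-one | C[C@@H]1CCC(=C(C)C)C(=O)[C@H]1CCO[Si](C)(C)C(C)(C)C
F2 | step 3 | (2R,3R)-2-{2-[(tert-butyldimethylsilyl)oxy]ethyl}-2,3-dimethyl-6-(propan-2-ylidene)cyclohexan-1-one | C[C@@H]1CCC(=C(C)C)C(=O)[C@]1(C)CCO[Si](C)(C)C(C)(C)C
F3 | step 3 | (2R,3R,6S)-2-{2-[(tert-butyldimethylsilyl)oxy]ethyl}-2,3-dimethyl-6-(2-methylhex-5-en-2-yl)cyclohexan-1-one | C[C@@H]1CC[C@@H](C(C)(C)CCC=C)C(=O)[C@]1(C)CCO[Si](C)(C)C(C)(C)C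
F4 | step 3 | 4-[(1S,3R,4R)-3-{2-[(tert-butyldimethylsilyl)oxy]ethyl}-3,4-dimethyl-2-oxocyclohexyl]-4-methylpentanal | C[C@@H]1CC[C@@H](C(C)(C)CCC=O)C(=O)[C@]1(C)CCO[Si](C)(C)C(C)(C)C
F5 | step 3 | tert-butyldimethyl{2-[(1R,2R,4aS)-1,2,5,5-tetramethyl-1,2,3,4,4a,5,6,7-octahydronaphthalen-1-yl]ethoxy}silane | CC(C)(C)[Si](C)(C)OCC[C@@]1(C)C2=CCCC(C)(C)[C@@H]2CC[C@H]1C
F6 | step 5 | tert-butyl 2-[(1R,3S,6R)-1,6-dimethyl-2-methylidene-3-(2-methylhex-5-en-2-yl)cyclohexyl]acetate | C[C@@H]1CC[C@@H](C(C)(C)CCC=C)C(=C)[C@]1(C)CC(=O)OC(C)(C)C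
F7 | step 10 | S-ethyl (2E)-but-2-enethioate | C/C=C/C(=O)SCC
F8 | step 10 | S-ethyl (3R)-3-methyl-5-[(1R,2R,4aS)-1,2,5,5-tetramethyl-1,2,3,4,4a,5,6,7-octahydronaphthalen-1-yl]pentanethioate | C[C@H](CC[C@@]1(C)C2=CCCC(C)(C)[C@@H]2CC[C@H]1C)CC(=O)SCC
F9 | step 10 | (3R)-3-methyl-5-[(1R,2R,4aS)-1,2,5,5-tetramethyl-1,2,3,4,4a,5,6,7-octahydronaphthalen-1-yl]pentanoic acid | C[C@H](CC[C@@]1(C)C2=CCCC(C)(C)[C@@H]2CC[C@H]1C)CC(=O)O
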